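The numbers in the tables stem from a simulated flask with constants of no real substance, noise included.

**Easy rate.** The easy step is to read the fall of target. In the dusk run at 60 °C target drops from 27.0% to 5.1% between 0.667 min and 3.00 min, which reads as a first-order loss of 0.714 min⁻¹. The summer run at 45 °C reads 0.0884 min⁻¹, while its target plus side product A stays steady, from 57.9% to 59.8%.

| setting | summer | dusk | autumn | noon | Saturday's | Friday's | Sunday's | Monday's |
|---|---|---|---|---|---|---|---|---|
| substrate | 0.20 M | 0.20 M | 0.20 M | 0.40 M | 0.20 M | 0.20 M (fed, over 6.0 min) | 0.20 M | 0.20 M |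
| reagent | 0.19 M | 0.27 M | 0.42 M | 0.19 M | 0.190 M | 0.190 M | 0.190 M (fed, over 6.0 min) | 0.190 M (fed, over 6.0 min) |
| temperature | 45 °C | 60 °C | 45 °C | 60 °C | 60 °C | 60 °C |  | 60 °C |
| remark | run made earlier | run made earlier | run made earlier | run made earlier | everything together at the start | all else is in the flask from the start; the feed brings no volume worth counting | the addition at 20 °C, then warmed to 60 °C; the feed brings no volume worth counting | all else is in the flask from the start; the feed brings no volume worth counting |
| time |  |  |  |  | 8.0 min | 8.0 min | 8.0 min | 8.0 min |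

| run | time / min | target / % | side product A / % |
|---|---|---|---|
| summer | 0.833 | 40.6 | 17.3 |
| summer | 3.00 | 36.9 | 25.1 |
| summer | 5.00 | 28.8 | 31.9 |
| summer | 6.00 | 28.2 | 34.4 |
| summer | 10.0 | 18.4 | 40.8 |
| summer | 12.0 | 16.2 | 45.5 |
| summer | 15.0 | 11.6 | 48.2 |
| dusk | 0.667 | 27.0 | 33.8 |
| dusk | 1.33 | 16.8 | 46.1 |
| dusk | 2.00 | 12.0 | 53.6 |
| dusk | 3.00 | 5.1 | 60.0 |
| dusk | 4.00 | 3.7 | 63.1 |
| dusk | 5.00 | 1.9 | 64.8 |
| autumn | 0.833 | 64.4 | 8.2 |
| autumn | 1.33 | 64.4 | 11.6 |
| autumn | 2.00 | 59.7 | 12.7 |
| autumn | 3.00 | 57.8 | 15.6 |
| autumn | 4.00 | 53.2 | 18.5 |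
| autumn | 6.00 | 46.5 | 23.0 |
| autumn | 10.0 | 36.7 | 31.0 |
| noon | 1.00 | 8.6 | 34.3 |
| noon | 2.00 | 3.2 | 42.2 |
| noon | 3.00 | 1.7 | 45.6 |
| noon | 4.00 | 1.2 | 46.5 |
| noon | 5.00 | 0 | 48.9 |

(scatter of a reading: 1 percentage point)



1. which flask leads in share of target in target plus side product A ("all alike" within 1.5 percentage points) (Saturday's / Friday's / Sunday's / Monday's / all alike)
2. share of target in target plus side product A at the end, Saturday's
3. share of target in target plus side product A at the end, Friday's
4. share of target in target plus side product A at the end, Sunday's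
5. share of target in target plus side product A at the end, Monday's

**Cold feed.** Carrying the same fall in rate down to 20 °C gives 0.00272 min⁻¹, far below the hot rate, so the cold feed of Sunday's flask costs target about 1.62% on this reckoning.

**Hot survival.** Target's lifetime at 60 °C is 1.40 min, and Sunday's flask stays hot for 2.00 min, which is longer. That gives 0.240. This hot survival, the fraction of the target standing at heat-on that outlasts the hot time at first-order loss, is the quantity to carry.

**My numbers.** Summer's early selectivity, target in target plus side product A, reads 70.1%; taking it for Sunday's flask is my assumption, and it gives 16.8%. Saturday's flask, hot throughout, gives 0.231% on the same assumed share. Friday's flask, taken as making its target evenly through the hot feed, gives 3.87%. Monday's flask, assumed to have noon's early share of 20.0%, gives 1.11%. On this reckoning Sunday's flask leads.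

**Weak link.** The hot rate rests on one pair of readings. The noon run, with other charges and its own scatter, reads 0.811 min⁻¹, which on my reckoning makes Sunday's share 13.9% and Friday's 2.83%, so Sunday's lead stands.

**The forecast.** It names Sunday's, with 0.4% for Saturday's, 7% for Friday's, 15% for Sunday's and 1.5% for Monday's, on the ground that "Sunday makes target cold, where decay is negligible, then has only 2 min at 60 °C". For the initial share it takes 0.6, where I take summer's reading.

**The flasks.** Sunday's leads with 12.8%, against 2.59% for Friday's, 0.140% for Saturday's and 0.0146% for Monday's, under this scheme: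

    substrate + reagent ⇌ target (K = 7.50 M⁻¹, k = 21.0 M⁻¹ min⁻¹, Ea = 39.0 kJ mol⁻¹, ΔH = −73.0 kJ mol⁻¹)
    substrate → side product A (k = 1.90 min⁻¹, Ea = 90.0 kJ mol⁻¹)
    2 substrate → side product B (k = 9.60 M⁻¹ min⁻¹, Ea = 60.0 kJ mol⁻¹)
    reagent + target → over-reaction product (k = 0.240 M⁻¹ min⁻¹, Ea = 78.0 kJ mol⁻¹)
    (constants at 60 °C)

In Sunday's flask target stands at 39.2% at the change of temperature and 6.33% at the end, a kept fraction of 0.161, lower than the hot survival of 0.240. Sunday's flask left until 30 min has 24.0 min hot, a hot survival of 3.58 × 10⁻⁸, and its share reads 0%.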